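**Retrosynthetic overview**
- Target ⇐ chemoselective opening of the strained trans 12,6α-lactone of an 8α-acyloxy-1β-hydroxy-15-oxo-eudesmanolide; the lactone masks 6-OH and C-12 until the last step.
- Eudesmanolide core ⇐ cationic double cyclization (C5–C10, then C3–C4) of an acyclic butyrolactone that carries a vinyl ketone (as its silyloxydiene) and an α,β-unsaturated dimethyl acetal; rings B and A form in one operation.
- Cyclization precursor ⇐ indium Barbier union (C7–C8) of a 5-alkenyl-3-(bromomethyl)butenolide with 3-methyl-4-oxohex-5-enal; C-7 and C-8 are set from C-6.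
- Butenolide ⇐ asymmetric alkynylation of (E)-4,4-dimethoxybut-2-enal with methyl propiolate (sets C-6), then conjugate hydroalumination, hydroxymethylation and lactonization.
- Ring order: lactone ring first, then rings B and A together, lactone opened last.

Assumption: eudesmane numbering (C-1 to C-15; β = face of the angular methyl) is used for all intermediates, and the ProPhenol antipode written in step 1 is taken to give the (R)-carbinol; if its sense is the reverse, the enantiomeric ligand is used.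

**Step 1**
Reactants: 1 (E)-4,4-dimethoxybut-2-enal; 2 methyl propiolate
Product: 3 methyl (4R,5E)-4-hydroxy-7,7-dimethoxyhept-5-en-2-ynoate
Conditions: Zn(CH3)2 (3 equiv), (S,S)-2,6-bis{[2-(hydroxydiphenylmethyl)pyrrolidin-1-yl]methyl}-4-methylphenol (ProPhenol, 20 mol %), Ph3P=O (40 mol %), toluene, 4 °C; aq. NH4Cl
Reagents that add atoms: none
Why: Trost-type ProPhenol–dizinc catalysed asymmetric alkynylation delivers the zinc acetylide of the propiolate to one face of the enal and sets C-6 (R), the only stereocentre fixed by a chiral reagent.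

**Step 2**
Reactants: 3 methyl (4R,5E)-4-hydroxy-7,7-dimethoxyhept-5-en-2-ynoate; 4 paraformaldehyde
Product: 6 (5R)-3-(hydroxymethyl)-5-[(E)-3,3-dimethoxyprop-1-enyl]furan-2(5H)-one, via open-chain Z diol ester 5 (not isolated)
Conditions: (i-C4H9)2AlH (2.2 equiv), THF–HMPA, 0 °C; then (CH2O)n, 0 °C → rt; aq. KNaC4H4O6
Reagents that add atoms: none
Why: conjugate syn hydroalumination of the ynoate (vinylalumination) gives an α-alumino enoate that is hydroxymethylated at C-11 on the side remote from the C-6 substituent, so the γ-hydroxyl and the ester are cis and lactonize on work-up while C-6 is untouched.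

**Step 3**
Reactants: 6 (5R)-3-(hydroxymethyl)-5-[(E)-3,3-dimethoxyprop-1-enyl]furan-2(5H)-one
Product: 7 (5R)-3-(bromomethyl)-5-[(E)-3,3-dimethoxyprop-1-enyl]furan-2(5H)-one
Conditions: CBr4, PPh3, CH2Cl2, 0 °C
Reagents that add atoms: carbon tetrabromide, BrC(Br)(Br)Br
Why: Appel bromination of the primary allylic alcohol is neutral and spares the acetal and the base-labile C-6 hydrogen.

**Step 4**
Reactants: 8 2-methylpent-4-enal (racemic); 9 vinylmagnesium bromide
Product: 10 4-methylhepta-1,6-dien-3-ol (diastereomer mixture)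
Conditions: THF, −78 → 0 °C; aq. NH4Cl
Reagents that add atoms: none
Why: Grignard 1,2-addition; both stereocentres are erased later (carbinol in step 5, methyl-bearing carbon in step 8), so no control is needed.

**Step 5**
Reactants: 10 4-methylhepta-1,6-dien-3-ol
Product: 11 4-methylhepta-1,6-dien-3-one (racemic)
Conditions: Dess–Martin periodinane, CH2Cl2, 0 °C → rt
Reagents that add atoms: none
Why: Dess–Martin oxidation gives the vinyl ketone under non-basic conditions that avoid Michael polymerization.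

**Step 6**
Reactants: 11 4-methylhepta-1,6-dien-3-one
Product: 12 3-methyl-4-oxohex-5-enal (racemic)
Conditions: O3 (1.0 equiv), CH2Cl2, −78 °C; then PPh3, −78 °C → rt
Reagents that add atoms: ozone, [O-][O+]=O
Why: ozonolysis with reductive work-up cleaves the electron-rich isolated terminal alkene much faster than the electron-poor enone double bond.

**Step 7**
Reactants: 7 (5R)-3-(bromomethyl)-5-[(E)-3,3-dimethoxyprop-1-enyl]furan-2(5H)-one; 12 3-methyl-4-oxohex-5-enal
Product: 13 (4R,5R)-4-[(1S)-1-hydroxy-3-methyl-4-oxohex-5-enyl]-5-[(E)-3,3-dimethoxyprop-1-enyl]-3-methylideneoxolan-2-one (1:1 epimers at C-10)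
Conditions: In powder, THF/H2O (1:1), rt
Reagents that add atoms: none
Why: indium Barbier allylation with γ-attack of the cyclic allylindium through a chair transition state adds the aldehyde to C-7 on the ring face opposite the C-6 alkenyl group (trans lactone) and, because the ring holds C-6 trans to the CH2–In carbon, with the aldehyde chain equatorial (7,8-anti), so C-7 and C-8 are both set from C-6.

**Step 8**
Reactants: 13 (4R,5R)-4-[(1S)-1-hydroxy-3-methyl-4-oxohex-5-enyl]-5-[(E)-3,3-dimethoxyprop-1-enyl]-3-methylideneoxolan-2-one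
Product: 16 (4βH,5αH,6βH,7αH)-8α-hydroxy-15,15-dimethoxy-1-oxoeudesm-11(13)-en-12,6α-olide, via bis-silyl dienol ether 14 (not isolated), via tricyclic silyl enol ether 15 (not isolated)
Conditions: Et3N (2.1 equiv), TMSOTf (2.6 equiv), CH2Cl2 (0.01 M), −78 → −30 °C; then aq. citric acid, THF, 0 °C
Reagents that add atoms: none
Why: Proposed new method: the vinyl ketone is turned in situ into its 2-silyloxydiene (and 8-OH into its silyl ether), the excess silyl triflate ionizes the unsaturated acetal to a methoxyallyl cation, Mukaiyama–Michael attack of C-10 on C-5 is followed by closure of the new enol ether carbon C-4 onto the silyl-activated enone carbon C-3 and recapture of methoxide, so rings B and A form in one operation through a chair transition state that keeps the 8-silyloxy group, the trans-fused lactone, C-1 and C-4 equatorial and therefore gives 10β-methyl, 5α-H and the 4α acetal carbon, the closest known reactions being the intramolecular ionic Diels–Alder reaction of unsaturated acetals and the silyl triflate–amine intramolecular double Michael reaction.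

**Step 9**
Reactants: 17 ethyl 2-(hydroxymethyl)acrylate
Product: 18 ethyl 2-[(tert-butyldimethylsilyloxy)methyl]acrylate
Conditions: TBSCl, imidazole, DMF, 0 °C → rt
Reagents that add atoms: tert-butyldimethylsilyl chloride, CC(C)(C)[Si](C)(C)Cl
Why: standard silyl ether protection of a primary alcohol.

**Step 10**
Reactants: 18 ethyl 2-[(tert-butyldimethylsilyloxy)methyl]acrylate
Product: 19 2-[(tert-butyldimethylsilyloxy)methyl]acrylic acid
Conditions: LiOH, THF/H2O, 0 °C → rt; then HCl (aq.) to pH 4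
Reagents that add atoms: lithium hydroxide, [Li+].[OH-]
Why: ester saponification; the primary silyl ether survives aqueous LiOH.

**Step 11**
Reactants: 16 (4βH,5αH,6βH,7αH)-8α-hydroxy-15,15-dimethoxy-1-oxoeudesm-11(13)-en-12,6α-olide; 19 2-[(tert-butyldimethylsilyloxy)methyl]acrylic acid
Product: 20 (4βH,5αH,6βH,7αH)-8α-{2-[(tert-butyldimethylsilyloxy)methyl]acryloyloxy}-15,15-dimethoxy-1-oxoeudesm-11(13)-en-12,6α-olide
Conditions: DCC, DMAP (cat.), CH2Cl2, 0 °C → rt
Reagents that add atoms: none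
Why: Steglich esterification of the only free hydroxyl (equatorial 8α-OH); no stereocentre is touched.

**Step 12**
Reactants: 20 (4βH,5αH,6βH,7αH)-8α-{2-[(tert-butyldimethylsilyloxy)methyl]acryloyloxy}-15,15-dimethoxy-1-oxoeudesm-11(13)-en-12,6α-olide
Product: 21 (4βH,5αH,6βH,7αH)-8α-{2-[(tert-butyldimethylsilyloxy)methyl]acryloyloxy}-1β-hydroxy-15,15-dimethoxyeudesm-11(13)-en-12,6α-olide
Conditions: NaBH4, CeCl3·7H2O, MeOH/THF, −78 → −40 °C
Reagents that add atoms: none
Why: Luche 1,2-reduction of the C-1 ketone with axial hydride delivery from the α face, anti to the angular methyl, gives the equatorial 1β-alcohol (as in the borohydride reduction of the Wieland–Miescher ketone), and CeCl3 at low temperature suppresses conjugate reduction of the α-methylene lactone.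

**Step 13**
Reactants: 21 (4βH,5αH,6βH,7αH)-8α-{2-[(tert-butyldimethylsilyloxy)methyl]acryloyloxy}-1β-hydroxy-15,15-dimethoxyeudesm-11(13)-en-12,6α-olide
Product: 22 (4βH,5αH,6βH,7αH)-1β-hydroxy-8α-[2-(hydroxymethyl)acryloyloxy]-15-oxoeudesm-11(13)-en-12,6α-olide
Conditions: HCl (1 M aq.), THF, 0 °C → rt
Reagents that add atoms: water, O
Why: acid hydrolysis removes the dimethyl acetal and the primary silyl ether together, any C-4 epimer equilibrates to the equatorial 4α-aldehyde, and the lactone keeps 6-OH and C-12 inert to acid.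

**Step 14**
Reactants: 22 (4βH,5αH,6βH,7αH)-1β-hydroxy-8α-[2-(hydroxymethyl)acryloyloxy]-15-oxoeudesm-11(13)-en-12,6α-olide
Product: 23 1β,6α-dihydroxy-8α-[2-(hydroxymethyl)acryloyloxy]-15-oxoeudesm-11(13)-en-12-oic acid (1R,4R,5S,6R,7S,8S,10R; CNP0599450.1)
Conditions: LiOH (1.1 equiv), THF/H2O, 0 °C; then HCl (aq.) to pH 5 at 0 °C
Reagents that add atoms: lithium hydroxide, [Li+].[OH-]
Why: chemoselective saponification, in which the strained trans-fused α-methylene-γ-lactone is opened by hydroxide faster than the hindered secondary acrylate at C-8, frees 6α-OH and the C-12 acid without touching a stereocentre.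

**Compound list**
1 | (E)-4,4-dimethoxybut-2-enal | COC(OC)/C=C/C=O | starting material
2 | methyl propiolate | C#CC(=O)OC | starting material
3 | methyl (4R,5E)-4-hydroxy-7,7-dimethoxyhept-5-en-2-ynoate | COC(=O)C#C[C@H](O)/C=C/C(OC)OC | intermediate
4 | paraformaldehyde (formaldehyde source) | C=O | starting material
5 | methyl (2Z,4R,5E)-4-hydroxy-2-(hydroxymethyl)-7,7-dimethoxyhepta-2,5-dienoate | COC(=O)/C(CO)=C\[C@H](O)/C=C/C(OC)OC | intermediate
6 | (5R)-3-(hydroxymethyl)-5-[(E)-3,3-dimethoxyprop-1-enyl]furan-2(5H)-one | OCC1=C[C@@H](/C=C/C(OC)OC)OC1=O | intermediate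
7 | (5R)-3-(bromomethyl)-5-[(E)-3,3-dimethoxyprop-1-enyl]furan-2(5H)-one | BrCC1=C[C@@H](/C=C/C(OC)OC)OC1=O | intermediate
8 | 2-methylpent-4-enal (racemic) | C=CCC(C)C=O | starting material
9 | vinylmagnesium bromide | C=C[Mg]Br | starting material
10 | 4-methylhepta-1,6-dien-3-ol (diastereomer mixture) | C=CCC(C)C(O)C=C | intermediate
11 | 4-methylhepta-1,6-dien-3-one (racemic) | C=CCC(C)C(=O)C=C | intermediate
12 | 3-methyl-4-oxohex-5-enal (racemic) | O=CCC(C)C(=O)C=C | intermediate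
13 | (4R,5R)-4-[(1S)-1-hydroxy-3-methyl-4-oxohex-5-enyl]-5-[(E)-3,3-dimethoxyprop-1-enyl]-3-methylideneoxolan-2-one (1:1 epimers at C-10) | C=CC(=O)C(C)C[C@H](O)[C@H]1C(=C)C(=O)O[C@@H]1/C=C/C(OC)OC | intermediate
14 | 8-O-trimethylsilyl ether of 13 with the ketone as its 2-(trimethylsilyloxy)-1,3-diene (E/Z mixture at C-1=C-10) | C=CC(O[Si](C)(C)C)=C(C)C[C@H](O[Si](C)(C)C)[C@H]1C(=C)C(=O)O[C@@H]1/C=C/C(OC)OC | intermediate
15 | (4βH,5αH,6βH,7αH)-15,15-dimethoxy-1,8α-bis(trimethylsilyloxy)eudesma-1,11(13)-dien-12,6α-olide | C[Si](C)(C)O[C@H]1C[C@]2(C)[C@@H]([C@H]3OC(=O)C(=C)[C@@H]31)[C@H](C(OC)OC)CC=C2O[Si](C)(C)C | intermediate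
16 | (4βH,5αH,6βH,7αH)-8α-hydroxy-15,15-dimethoxy-1-oxoeudesm-11(13)-en-12,6α-olide | O[C@H]1C[C@]2(C)[C@@H]([C@H]3OC(=O)C(=C)[C@@H]31)[C@H](C(OC)OC)CCC2=O | intermediate
17 | ethyl 2-(hydroxymethyl)acrylate | C=C(CO)C(=O)OCC | starting material
18 | ethyl 2-[(tert-butyldimethylsilyloxy)methyl]acrylate | C=C(CO[Si](C)(C)C(C)(C)C)C(=O)OCC | intermediate
19 | 2-[(tert-butyldimethylsilyloxy)methyl]acrylic acid | C=C(CO[Si](C)(C)C(C)(C)C)C(=O)O | intermediate
20 | (4βH,5αH,6βH,7αH)-8α-{2-[(tert-butyldimethylsilyloxy)methyl]acryloyloxy}-15,15-dimethoxy-1-oxoeudesm-11(13)-en-12,6α-olide | C=C(CO[Si](C)(C)C(C)(C)C)C(=O)O[C@H]1C[C@]2(C)[C@@H]([C@H]3OC(=O)C(=C)[C@@H]31)[C@H](C(OC)OC)CCC2=O | intermediate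
21 | (4βH,5αH,6βH,7αH)-8α-{2-[(tert-butyldimethylsilyloxy)methyl]acryloyloxy}-1β-hydroxy-15,15-dimethoxyeudesm-11(13)-en-12,6α-olide | C=C(CO[Si](C)(C)C(C)(C)C)C(=O)O[C@H]1C[C@]2(C)[C@@H]([C@H]3OC(=O)C(=C)[C@@H]31)[C@H](C(OC)OC)CC[C@H]2O | intermediate
22 | (4βH,5αH,6βH,7αH)-1β-hydroxy-8α-[2-(hydroxymethyl)acryloyloxy]-15-oxoeudesm-11(13)-en-12,6α-olide | C=C(CO)C(=O)O[C@H]1C[C@]2(C)[C@@H]([C@H]3OC(=O)C(=C)[C@@H]31)[C@H](C=O)CC[C@H]2O | intermediate
23 | 1β,6α-dihydroxy-8α-[2-(hydroxymethyl)acryloyloxy]-15-oxoeudesm-11(13)-en-12-oic acid (1R,4R,5S,6R,7S,8S,10R) | C=C(CO)C(=O)O[C@H]1C[C@]2(C)[C@@H]([C@@H](O)[C@@H]1C(=C)C(=O)O)[C@H](C=O)CC[C@H]2O | target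

**Step count**
Total steps: 14. Longest linear sequence: 9 steps (1 → 23 through steps 1, 2, 3, 7, 8, 11, 12, 13, 14).

**Steps most likely to fail, with fallbacks**

Step 2 (hydroalumination, hydroxymethylation and lactonization on a free γ-hydroxy ynoate). The fallback sets out from 3 and comes back at 6. Palladium-catalysed syn hydrostannation of the ynoate ((n-C4H9)3SnH, Pd(PPh3)4 cat., THF, 0 °C) places tin on the α-carbon, and the cis γ-hydroxy ester closes to (5R)-3-(tributylstannyl)-5-[(E)-3,3-dimethoxyprop-1-enyl]furan-2(5H)-one F1. Iododestannylation (I2, CH2Cl2, 0 °C) gives (5R)-3-iodo-5-[(E)-3,3-dimethoxyprop-1-enyl]furan-2(5H)-one F2. Stille coupling of F2 with (tributylstannyl)methanol (Pd(PPh3)4, CuI, dioxane, 60 °C) gives 6.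

Step 8 (cationic bicyclization). The risks are γ-deprotonation of the methoxyallyl cation, attack on the α-methylene lactone, and cis fusion. The fallback sets out from 13 and comes back at 16, using a neutral enal as dienophile.
- Mild acetal hydrolysis (PPTS, acetone/H2O) gives the enal (4R,5R)-4-[(1S)-1-hydroxy-3-methyl-4-oxohex-5-enyl]-3-methylidene-5-[(E)-3-oxoprop-1-enyl]oxolan-2-one F3.
- TBSOTf/Et3N (CH2Cl2, −78 °C) gives the isolable 8-O-TBS 2-(tert-butyldimethylsilyloxy)diene enal F4.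
- A thermal or (CH3)2AlCl-promoted intramolecular Diels–Alder reaction (toluene, 90 °C or CH2Cl2, −40 °C) gives the tricyclic 1,8α-bis(tert-butyldimethylsilyloxy)-15-oxoeudesma-1,11(13)-dien-12,6α-olide F5.
- HF·pyridine (THF, 0 °C) gives 8α-hydroxy-1,15-dioxoeudesm-11(13)-en-12,6α-olide F6.
- Chemoselective acetalization of the aldehyde (HC(OMe)3, PPTS, MeOH) gives 16.

Step 14 (lactone hydrolysis in the presence of the C-8 ester; the ester may also cleave, or the product may relactonize). The fallback sets out from 16 and comes back at 23, opening the lactone before the C-8 ester exists and ending with a neutral deprotection.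
- LiOH (THF/H2O), then allyl bromide (DMF) gives allyl 6α,8α-dihydroxy-15,15-dimethoxy-1-oxoeudesm-11(13)-en-12-oate F7.
- Regioselective Steglich acylation of the less hindered 8α-OH with 19 gives allyl 8α-{2-[(tert-butyldimethylsilyloxy)methyl]acryloyloxy}-6α-hydroxy-15,15-dimethoxy-1-oxoeudesm-11(13)-en-12-oate F8.
- Luche reduction gives allyl 8α-{2-[(tert-butyldimethylsilyloxy)methyl]acryloyloxy}-1β,6α-dihydroxy-15,15-dimethoxyeudesm-11(13)-en-12-oate F9.
- Aqueous HCl/THF gives allyl 1β,6α-dihydroxy-8α-[2-(hydroxymethyl)acryloyloxy]-15-oxoeudesm-11(13)-en-12-oate F10.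
- Pd(PPh3)4 with morpholine (THF, rt) removes the allyl ester and gives 23.

**Further compounds**
F1 | step 2 | (5R)-3-(tributylstannyl)-5-[(E)-3,3-dimethoxyprop-1-enyl]furan-2(5H)-one | CCCC[Sn](CCCC)(CCCC)C1=C[C@@H](/C=C/C(OC)OC)OC1=O
F2 | step 2 | (5R)-3-iodo-5-[(E)-3,3-dimethoxyprop-1-enyl]furan-2(5H)-one | IC1=C[C@@H](/C=C/C(OC)OC)OC1=O
F3 | step 8 | (4R,5R)-4-[(1S)-1-hydroxy-3-methyl-4-oxohex-5-enyl]-3-methylidene-5-[(E)-3-oxoprop-1-enyl]oxolan-2-one | C=CC(=O)C(C)C[C@H](O)[C@H]1C(=C)C(=O)O[C@@H]1/C=C/C=O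
F4 | step 8 | 8-O-TBS ether of F3 with the ketone as its 2-(tert-butyldimethylsilyloxy)-1,3-diene | C=CC(O[Si](C)(C)C(C)(C)C)=C(C)C[C@H](O[Si](C)(C)C(C)(C)C)[C@H]1C(=C)C(=O)O[C@@H]1/C=C/C=O
F5 | step 8 | (4βH,5αH,6βH,7αH)-1,8α-bis(tert-butyldimethylsilyloxy)-15-oxoeudesma-1,11(13)-dien-12,6α-olide | CC(C)(C)[Si](C)(C)O[C@H]1C[C@]2(C)[C@@H]([C@H]3OC(=O)C(=C)[C@@H]31)[C@H](C=O)CC=C2O[Si](C)(C)C(C)(C)C
F6 | step 8 | (4βH,5αH,6βH,7αH)-8α-hydroxy-1,15-dioxoeudesm-11(13)-en-12,6α-olide | O[C@H]1C[C@]2(C)[C@@H]([C@H]3OC(=O)C(=C)[C@@H]31)[C@H](C=O)CCC2=O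
F7 | step 14 | allyl 6α,8α-dihydroxy-15,15-dimethoxy-1-oxoeudesm-11(13)-en-12-oate | O[C@H]1C[C@]2(C)[C@@H]([C@@H](O)[C@@H]1C(=C)C(=O)OCC=C)[C@H](C(OC)OC)CCC2=O
F8 | step 14 | allyl 8α-{2-[(tert-butyldimethylsilyloxy)methyl]acryloyloxy}-6α-hydroxy-15,15-dimethoxy-1-oxoeudesm-11(13)-en-12-oate | C=C(CO[Si](C)(C)C(C)(C)C)C(=O)O[C@H]1C[C@]2(C)[C@@H]([C@@H](O)[C@@H]1C(=C)C(=O)OCC=C)[C@H](C(OC)OC)CCC2=O
F9 | step 14 | allyl 8α-{2-[(tert-butyldimethylsilyloxy)methyl]acryloyloxy}-1β,6α-dihydroxy-15,15-dimethoxyeudesm-11(13)-en-12-oate | C=C(CO[Si](C)(C)C(C)(C)C)C(=O)O[C@H]1C[C@]2(C)[C@@H]([C@@H](O)[C@@H]1C(=C)C(=O)OCC=C)[C@H](C(OC)OC)CC[C@H]2O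
F10 | step 14 | allyl 1β,6α-dihydroxy-8α-[2-(hydroxymethyl)acryloyloxy]-15-oxoeudesm-11(13)-en-12-oate | C=C(CO)C(=O)O[C@H]1C[C@]2(C)[C@@H]([C@@H](O)[C@@H]1C(=C)C(=O)OCC=C)[C@H](C=O)CC[C@H]2O
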